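In the flavonol, C3 of the pyranone ring C is an isolated one-carbon unit: its only carbon neighbours are C2 and the carbonyl carbon C4, and it bears nothing but oxygen. Excising it contracts ring C to the furanone of a 2-arylbenzofuran-3-one, which Friedel–Crafts acylation closes readily. The key step reinserts that carbon: dibromocarbene adds to the enol double bond of a 3-silyloxybenzofuran and the resulting cyclopropane opens, so one operation makes both bonds to C3 (C2–C3 and C3–C4) and turns the five-membered ring into ring C, delivered as a 3-bromoflavone. The precursor is the tert-butyldimethylsilyl enol ether of 4,6-bis(benzyloxy)-2-(4-methoxyphenyl)benzofuran-3-one; bromine is later exchanged for hydroxyl and the prenyl ether is made last.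

Key step: step 4

Assumption: bromo ester 2 is used as the racemate; its stereocentre (carried through 3, 4, 5 and 6) becomes sp2 in step 3, and the target has no stereocentre.

Design choices:
- The silyl group is tert-butyldimethylsilyl. A trimethylsilyl enol ether would be cleaved by tert-butoxide to the enolate before the carbene is captured; a triisopropylsilyl group would shield the double bond and resist the final desilylation.
- The ring A oxygens are benzyl ethers: inert to base, no alkene to compete for the carbene, and removable by hydrogenolysis once the bromine has gone.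
- After the key step the C3–Br bond is converted first, on the fully protected compound, so that the palladium catalyst meets neither a free phenol nor an allylic ether. The prenyl group comes last because its alkene would take the carbene and would not survive hydrogenolysis.

Step 1
Reactants: 1 3,5-bis(benzyloxy)phenol; 2 methyl 2-bromo-2-(4-methoxyphenyl)acetate (racemic)
Product: 4 racemic 2-[3,5-bis(benzyloxy)phenoxy]-2-(4-methoxyphenyl)acetic acid, via methyl ester 3 (not isolated)
Conditions: K2CO3, MeCN, 60 °C; then 2 M aq NaOH, MeOH, rt; then 1 M HCl to pH 2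
Reagents that add atoms: sodium hydroxide, [Na+].[OH-] (its oxygen becomes a carboxyl oxygen)
Why: Williamson ether synthesis, in which the phenoxide of 1 displaces the activated benzylic α-bromide of 2 by SN2 in a polar aprotic solvent that favours O- over C-alkylation, followed in the same flask by saponification of the methyl ester.

Step 2
Reactants: 4 racemic 2-[3,5-bis(benzyloxy)phenoxy]-2-(4-methoxyphenyl)acetic acid
Product: 6 racemic 4,6-bis(benzyloxy)-2-(4-methoxyphenyl)benzofuran-3(2H)-one, via mixed anhydride 5 (not isolated)
Conditions: TFAA, CH2Cl2, 0 °C → rt, Ar; then aq NaHCO3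
Reagents that add atoms: none
Why: Intramolecular Friedel–Crafts acylation, in which the mixed trifluoroacetic anhydride 5 acylates the ring carbon ortho to the ether oxygen (5-exo closure; the two ortho positions are equivalent and each is activated by one ortho and one para oxygen), while the absence of a strong Lewis acid spares the benzyl ethers and the bicarbonate wash cleaves any enol trifluoroacetate.

Step 3
Reactants: 6 racemic 4,6-bis(benzyloxy)-2-(4-methoxyphenyl)benzofuran-3(2H)-one
Product: 7 4,6-bis(benzyloxy)-3-(tert-butyldimethylsilyloxy)-2-(4-methoxyphenyl)benzofuran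
Conditions: TBSOTf, Et3N, CH2Cl2, 0 °C, Ar
Reagents that add atoms: tert-butyldimethylsilyl trifluoromethanesulfonate, CC(C)(C)[Si](C)(C)OS(=O)(=O)C(F)(F)F
Why: Soft enolisation and O-silylation (silyl enol ether formation), favoured because the C2–H is benzylic and flanked by the carbonyl and the ring oxygen and because enolisation makes the furan ring aromatic, so silylation should occur on oxygen only and removes the stereocentre.

Step 4
Reactants: 7 4,6-bis(benzyloxy)-3-(tert-butyldimethylsilyloxy)-2-(4-methoxyphenyl)benzofuran; 8 bromoform
Product: 10 5,7-bis(benzyloxy)-3-bromo-2-(4-methoxyphenyl)chromen-4-one, via dibromocyclopropane adduct 9 (not isolated)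
Conditions: CHBr3 (2 equiv), KOtBu (2.5 equiv, added in portions to 7 and CHBr3), toluene, −30 °C → rt; then 1 M HCl
Reagents that add atoms: bromoform, BrC(Br)Br
Why: Proposed new method: tert-butoxide deprotonates bromoform, the tribromomethyl anion loses bromide, and the electrophilic dibromocarbene adds in a concerted cheletropic [2+1] step to the C2=C3 bond of 7, which is the most electron-rich π bond because O1 donates into one end and the silyloxy oxygen into the other. In adduct 9 the bromine on the face of the furan ring atoms leaves while the shared C2–C3 bond opens in a disrotatory two-electron electrocyclic process (the only mode a cis-fused bicycle allows), which gives an aromatic 3-bromo-4-silyloxybenzopyrylium ion; bromide, tert-butoxide or the acidic work-up then takes the silyl group and leaves the C4 carbonyl. The closest known reaction types are the dihalocarbene homologation of cyclic silyl enol ethers to ring-enlarged 2-halo-enones and the Ciamician–Dennstedt enlargement of pyrroles and indoles to 3-halopyridines and 3-haloquinolines. Ring C is therefore not closed end to end but made by ring enlargement: the carbene carbon first bridges the two furan carbons (three-membered ring by [2+1] addition) and cleavage of the bond between them turns five ring atoms into six. No stereocentre has to be set, since both centres of racemic 9 return to sp2. The selectivity needed is chemoselectivity for the tetrasubstituted enol double bond over the alkoxy-substituted benzene rings and the benzylic C–H bonds, secured by the double oxygen donation (and by the absence of any other alkene, the prenyl group being withheld), together with opening of the cyclopropane instead of its survival, secured by the same two oxygens, which stabilise the developing cation.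

Step 5
Reactants: 10 5,7-bis(benzyloxy)-3-bromo-2-(4-methoxyphenyl)chromen-4-one
Product: 12 5,7-bis(benzyloxy)-3-hydroxy-2-(4-methoxyphenyl)chromen-4-one, via pinacol boronate 11 (not isolated)
Conditions: B2pin2, PdCl2(dppf) (5 mol %), KOAc, 1,4-dioxane, 85 °C; then NaBO3·4H2O, THF/H2O, rt
Reagents that add atoms: sodium perborate, [Na+].[O-]OB=O (oxygen of the 3-hydroxyl); bis(pinacolato)diboron, CC1(C)OB(OC1(C)C)B1OC(C)(C)C(C)(C)O1 (boron of 11 only)
Why: Miyaura borylation of the activated alkenyl C–Br bond followed by perborate oxidation of the C–B bond (1,2-shift of carbon from boron to oxygen, then hydrolysis) should give the enol that is the 3-hydroxyflavone, the acetate base and perborate being too mild to open the pyranone or touch the benzyl ethers.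

Step 6
Reactants: 12 5,7-bis(benzyloxy)-3-hydroxy-2-(4-methoxyphenyl)chromen-4-one
Product: 13 3,5,7-trihydroxy-2-(4-methoxyphenyl)chromen-4-one (kaempferide)
Conditions: H2 (1 atm), Pd/C (10 %), THF/MeOH, rt
Reagents that add atoms: none
Why: Catalytic hydrogenolysis of the two benzyl aryl ethers, under which the tetrasubstituted C2=C3 bond, the carbonyl and the aryl methyl ether should be inert, and which is placed after removal of bromine so that no hydrodebromination can occur.

Step 7
Reactants: 13 3,5,7-trihydroxy-2-(4-methoxyphenyl)chromen-4-one; 14 prenyl bromide (1-bromo-3-methylbut-2-ene)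
Product: 15 3,5-dihydroxy-2-(4-methoxyphenyl)-7-(3-methylbut-2-enyloxy)chromen-4-one (target)
Conditions: K2CO3 (1.1 equiv), prenyl bromide (1.05 equiv), DMF, 0 °C → rt, Ar
Reagents that add atoms: prenyl bromide, CC(C)=CCBr
Why: Williamson ether synthesis under acidity control, since the 7-hydroxyl is a vinylogous carboxylic acid without a hydrogen bond whereas the 3- and 5-hydroxyls are both chelated to the C4 carbonyl and distinctly less acidic, so one equivalent of carbonate should form only the 7-phenoxide, which attacks the primary carbon of prenyl bromide by SN2.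

Compound list
1 | 3,5-bis(benzyloxy)phenol | Oc1cc(OCc2ccccc2)cc(OCc2ccccc2)c1 | starting material
2 | methyl 2-bromo-2-(4-methoxyphenyl)acetate (racemic) | COC(=O)C(Br)c1ccc(OC)cc1 | starting material
3 | methyl 2-[3,5-bis(benzyloxy)phenoxy]-2-(4-methoxyphenyl)acetate (racemic) | COC(=O)C(Oc1cc(OCc2ccccc2)cc(OCc2ccccc2)c1)c1ccc(OC)cc1 | intermediate (not isolated)
4 | 2-[3,5-bis(benzyloxy)phenoxy]-2-(4-methoxyphenyl)acetic acid (racemic) | OC(=O)C(Oc1cc(OCc2ccccc2)cc(OCc2ccccc2)c1)c1ccc(OC)cc1 | intermediate
5 | 2-[3,5-bis(benzyloxy)phenoxy]-2-(4-methoxyphenyl)acetic trifluoroacetic anhydride (racemic) | O=C(OC(=O)C(F)(F)F)C(Oc1cc(OCc2ccccc2)cc(OCc2ccccc2)c1)c1ccc(OC)cc1 | intermediate (not isolated)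
6 | 4,6-bis(benzyloxy)-2-(4-methoxyphenyl)benzofuran-3(2H)-one (racemic) | COc1ccc(cc1)C1Oc2cc(OCc3ccccc3)cc(OCc3ccccc3)c2C1=O | intermediate
7 | 4,6-bis(benzyloxy)-3-(tert-butyldimethylsilyloxy)-2-(4-methoxyphenyl)benzofuran | COc1ccc(cc1)-c1oc2cc(OCc3ccccc3)cc(OCc3ccccc3)c2c1O[Si](C)(C)C(C)(C)C | intermediate (key-step precursor)
8 | bromoform | BrC(Br)Br | starting material
9 | 4,6-bis(benzyloxy)-1,1-dibromo-6b-(tert-butyldimethylsilyloxy)-1a-(4-methoxyphenyl)-1a,6b-dihydro-1H-cyclopropa[b][1]benzofuran (racemic; ring fusion necessarily cis) | COc1ccc(cc1)C12Oc3cc(OCc4ccccc4)cc(OCc4ccccc4)c3C1(O[Si](C)(C)C(C)(C)C)C2(Br)Br | intermediate (not isolated)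
10 | 5,7-bis(benzyloxy)-3-bromo-2-(4-methoxyphenyl)chromen-4-one | COc1ccc(cc1)-c1oc2cc(OCc3ccccc3)cc(OCc3ccccc3)c2c(=O)c1Br | intermediate (key-step product)
11 | 5,7-bis(benzyloxy)-2-(4-methoxyphenyl)-3-(4,4,5,5-tetramethyl-1,3,2-dioxaborolan-2-yl)chromen-4-one | COc1ccc(cc1)-c1oc2cc(OCc3ccccc3)cc(OCc3ccccc3)c2c(=O)c1B1OC(C)(C)C(C)(C)O1 | intermediate (not isolated)
12 | 5,7-bis(benzyloxy)-3-hydroxy-2-(4-methoxyphenyl)chromen-4-one | COc1ccc(cc1)-c1oc2cc(OCc3ccccc3)cc(OCc3ccccc3)c2c(=O)c1O | intermediate
13 | 3,5,7-trihydroxy-2-(4-methoxyphenyl)chromen-4-one (kaempferide) | COc1ccc(cc1)-c1oc2cc(O)cc(O)c2c(=O)c1O | intermediate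
14 | prenyl bromide (1-bromo-3-methylbut-2-ene) | CC(C)=CCBr | starting material
15 | 3,5-dihydroxy-2-(4-methoxyphenyl)-7-(3-methylbut-2-enyloxy)chromen-4-one | COc1ccc(-c2oc3cc(OCC=C(C)C)cc(O)c3c(=O)c2O)cc1 | target

Total step count: 7
Longest linear sequence: 7 steps (1 → 15; the route is fully linear)

Steps most likely to fail

Step 4 (key step, proposed new method). What may go wrong: tert-butoxide may strip the silyl group before the carbene is captured, so that the enolate is C-alkylated at C2 without ring growth; the carbene may also be consumed by ring A, or the adduct may fail to open. The fallback uses known chemistry and sets out from 1. Fries-type C-acetylation next to the hydroxyl (Ac2O, BF3·OEt2) should give 1-[2,4-bis(benzyloxy)-6-hydroxyphenyl]ethan-1-one F1. Claisen–Schmidt condensation with 4-methoxybenzaldehyde (KOH, EtOH) should give the chalcone (E)-1-[2,4-bis(benzyloxy)-6-hydroxyphenyl]-3-(4-methoxyphenyl)prop-2-en-1-one F2. Oxidative cyclisation (catalytic I2, DMSO, 130 °C) should give the flavone 5,7-bis(benzyloxy)-2-(4-methoxyphenyl)chromen-4-one F3. Lithiation at C3 (LiN(iPr)2, THF, −78 °C), trapping with B(OMe)3 as dimethyl [5,7-bis(benzyloxy)-2-(4-methoxyphenyl)-4-oxochromen-3-yl]boronate F4 and oxidation in the same flask (H2O2, AcOH) would deliver 12, where the route is rejoined before step 6.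

Step 5. What may go wrong: the C3 substituent may be lost as C–H, either by protodehalogenation of the organopalladium intermediate or by protodeboronation of the α-boryl enone before it is oxidised; coupling of the boronate with unreacted bromide is a second drain. The fallback sets out from 10 and replaces borylation–oxidation by a carbon–oxygen cross-coupling. Benzyl alcohol with Pd2(dba)3, the ligand tBuBrettPhos and Cs2CO3 in toluene at 90 °C should give 3,5,7-tris(benzyloxy)-2-(4-methoxyphenyl)chromen-4-one F5. A single hydrogenolysis (H2, Pd/C, THF/MeOH) then removes all three benzyl groups and returns to the route at 13.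

Step 7. What may go wrong: site selectivity may be poor, with alkylation at the 3-hydroxyl competing and leading to dialkylation. The fallback sets out from 13 and replaces acidity control by protecting-group differentiation. Peracetylation (Ac2O, pyridine) should give 2-(4-methoxyphenyl)-4-oxochromene-3,5,7-triyl triacetate F6. Selective removal of the most labile, 7-acetate (PhSH, imidazole, N-methylpyrrolidone, 0 °C) should give 7-hydroxy-2-(4-methoxyphenyl)-4-oxochromene-3,5-diyl diacetate F7. Alkylation of the only free hydroxyl with 14 (K2CO3, acetone) should give 2-(4-methoxyphenyl)-7-(3-methylbut-2-enyloxy)-4-oxochromene-3,5-diyl diacetate F8. Methanolysis of the two remaining acetates (K2CO3, MeOH, rt) arrives at 15.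

Further compounds
F1 | step 4 | 1-[2,4-bis(benzyloxy)-6-hydroxyphenyl]ethan-1-one | CC(=O)c1c(O)cc(OCc2ccccc2)cc1OCc1ccccc1
F2 | step 4 | (E)-1-[2,4-bis(benzyloxy)-6-hydroxyphenyl]-3-(4-methoxyphenyl)prop-2-en-1-one | COc1ccc(/C=C/C(=O)c2c(O)cc(OCc3ccccc3)cc2OCc2ccccc2)cc1
F3 | step 4 | 5,7-bis(benzyloxy)-2-(4-methoxyphenyl)chromen-4-one | COc1ccc(cc1)-c1cc(=O)c2c(OCc3ccccc3)cc(OCc3ccccc3)cc2o1
F4 | step 4 | dimethyl [5,7-bis(benzyloxy)-2-(4-methoxyphenyl)-4-oxochromen-3-yl]boronate (not isolated) | COB(OC)c1c(-c2ccc(OC)cc2)oc2cc(OCc3ccccc3)cc(OCc3ccccc3)c2c1=O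
F5 | step 5 | 3,5,7-tris(benzyloxy)-2-(4-methoxyphenyl)chromen-4-one | COc1ccc(cc1)-c1oc2cc(OCc3ccccc3)cc(OCc3ccccc3)c2c(=O)c1OCc1ccccc1
F6 | step 7 | 2-(4-methoxyphenyl)-4-oxochromene-3,5,7-triyl triacetate | COc1ccc(cc1)-c1oc2cc(OC(C)=O)cc(OC(C)=O)c2c(=O)c1OC(C)=O
F7 | step 7 | 7-hydroxy-2-(4-methoxyphenyl)-4-oxochromene-3,5-diyl diacetate | COc1ccc(cc1)-c1oc2cc(O)cc(OC(C)=O)c2c(=O)c1OC(C)=O
F8 | step 7 | 2-(4-methoxyphenyl)-7-(3-methylbut-2-enyloxy)-4-oxochromene-3,5-diyl diacetate | COc1ccc(cc1)-c1oc2cc(OCC=C(C)C)cc(OC(C)=O)c2c(=O)c1OC(C)=O
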